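Each molecule of racemization catalyst in the flask faces 200 molecules of left-handed substrate, and our question is how many of them it can turn over.

| flask | left-handed substrate | right-handed substrate | partner | racemization catalyst | added ligand | remark | time |
|---|---|---|---|---|---|---|---|
| oak | 17 mM | 17 mM | 102 mM | 0.17 mM | 0.93 mM | run made earlier |  |
| cedar | 68 mM | 68 mM | 102 mM | 0.17 mM | 0.93 mM | run made earlier |  |
| elm | 34 mM | 34 mM | 51 mM | 0.17 mM | 0.93 mM | run made earlier |  |
| flask | 34 mM | 34 mM | 102 mM | 0.17 mM | 0.93 mM |  | 5.0 min |

| run | time / min | left-handed product / % | right-handed product / % |
|---|---|---|---|
| oak | 0.417 | 37 | 19 |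
| oak | 0.833 | 41 | 28 |
| oak | 1.33 | 49 | 33 |
| oak | 1.50 | 52 | 36 |
| oak | 2.00 | 53 | 37 |
| oak | 2.50 | 51 | 42 |
| oak | 3.00 | 54 | 43 |
| cedar | 0.250 | 23 | 10 |
| cedar | 0.333 | 28 | 10 |
| cedar | 0.500 | 30 | 17 |
| cedar | 0.833 | 38 | 16 |
| cedar | 1.33 | 36 | 22 |
| cedar | 2.00 | 44 | 24 |
| cedar | 3.00 | 45 | 27 |
| elm | 0.250 | 14 | 7 |
| elm | 0.417 | 22 | 10 |
| elm | 0.833 | 29 | 14 |
| elm | 1.50 | 36 | 18 |
| elm | 3.00 | 41 | 24 |

(scatter of a reading: 2 percentage points)

- partner is single-handed; left-handed substrate and right-handed substrate are mirror images of each other, charged as a racemate, each of them at the stated concentration
- an excess is the difference of the two amounts in percent of their sum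
- an excess is below zero if the other one leads
- the handed part of partner does not stay in what it makes, so the products of the two hands are mirror images too

- left-handed product and right-handed product together, in percent of the left-handed substrate and right-handed substrate charged together, at 5.0 min
- excess of left-handed product over right-handed product in the product at 5.0 min
- whether the exchange between left-handed substrate and right-handed substrate keeps pace with the reaction: how far the product's excess at 5.0 min gets from its value without exchange to its value with instant exchange (above 80 % keeps pace, below 20 % hardly takes part, else lags behind)

In oak the partner takes left-handed substrate faster than right-handed substrate, while the catalyst turns one hand into the other. We read the ratio of the two rate constants, the selectivity factor, from the first oak reading, treating exchange as small so early: it is the logarithm of the unreacted share of one hand over that of the other.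

selectivity factor = 2.82

With instant exchange the two substrates stay equal, so products form in that ratio, and the product excess is 47.6 %. Near full conversion, reaching this in the flask means moving that share of one hand's charge across, which per catalyst molecule is

turnovers needed = 95.2

Now we ask what the catalyst delivers. Oak's last three readings of left-handed product average 52.7 %, good to 1.2 percentage points. What stands above the charge of left-handed substrate came through exchange, so we divide that amount by c(racemization catalyst):

oak turnover number, the net molecules moved across per molecule of catalyst charged, = 5.33

The flask has the same c(partner) as oak, so we assume that the catalyst works for the same time; we also take the exchange to grow with the gap between the hands, and at a like stage the flask's gap is twice oak's. Our reckoning: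

flask turnover number = 10.7, moving 1.81 mM

That is 11.2 % of the way, below 20 %, so we expect that the exchange hardly takes part, adding about 5.3 points of excess.

The forecast gave 97 %, 13 % and "lags behind", holding that “Exchange therefore isn't first-order in substrate” and moving about 4 mM, where we move 1.81 mM.

    partner + left-handed substrate → left-handed product (k = 0.550 M⁻¹ s⁻¹)
    partner + right-handed substrate → right-handed product (k = 0.180 M⁻¹ s⁻¹)
    left-handed substrate + racemization catalyst ⇌ right-handed substrate + racemization catalyst, rate k3*[racemization catalyst]*[left-handed substrate] forward; the back reaction follows from the equilibrium constant (k = 56.0 M⁻¹ s⁻¹)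
    racemization catalyst + added ligand ⇌ idle complex, settled at all times (K = 520 M⁻¹)
    partner + racemization catalyst → spent catalyst (k = 0.860 M⁻¹ s⁻¹)

The flask gives 96.2 % with an excess of 7.79 %, which is 8.0 % of the way, so the exchange hardly takes part. Spent catalyst already stands at 75.1 % of the catalyst charged after 0.500 min, when right-handed substrate is still 31.7 % of the two substrates charged. Counted as in oak, where it read 5.33, the flask's turnover number is 7.42. In the neighbour flask with 170 mM of partner, 99.9 % at an excess of 2.07 % gives a turnover number of 3.86.

(The numbers in the tables were generated by integration from invented constants; noise was put on by code.)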